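**Retrosynthetic overview**

1. The target is a 2,3-cis-(2R,3R)-2,3-dihydrobenzofuran (ring A = benzene ring, ring B = dihydrofuran ring, benzofuran numbering). The exocyclic methylene of the 2-propenal unit comes last, by α-methylenation of a C2–CH2–CHO aldehyde, and both isovalerates come from the free carbinols by acylation.
2. The (R)-carbinol on C5 comes from a C5 acetyl group by catalyst-controlled transfer hydrogenation; the acetyl group is placed on C5–H of ring A by para-bromination (O1 directs to C5) and Stille coupling.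
3. C2 and C3 are set together, cis, by dynamic kinetic resolution in the transfer hydrogenation of a 2-substituted benzofuran-3(2H)-one, in which C2 is epimerizable.
4. Key disconnection: ring B is cut at O1–C7a and C3–C3a, which leads to benzyne and α-hydroxy-γ-butyrolactone in a formal (3+2) annulation. Ring A is bought; ring B is the only ring formed (step 1).
5. Enabling feature: in ring B, O1 sits on C2 next to the oxygen-bearing C3, so O1–C2–C3 is an α-hydroxy carbonyl unit (nucleophilic O, electrophilic C) that matches the adjacent ring A carbons C7a/C3a as an aryne. The two propenal carbons attached beyond C2 (C-α and CHO) are the β- and γ-carbons of the lactone.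

Key step: step 1

Assumption: lactone 1 is used as the racemate, because C2 stays configurationally labile until step 3; benzofuran numbering (O1, C2, C3, C3a, C4 to C7, C7a) is used for all intermediates.

**Route**

Step 1
Reactants: 1 racemic α-hydroxy-γ-butyrolactone (3-hydroxyoxolan-2-one); 2 2-(trimethylsilyl)phenyl trifluoromethanesulfonate
Product: 6 racemic 2-(2-hydroxyethyl)-1-benzofuran-3(2H)-one, via sodium alkoxide 3 (not isolated), via benzyne 4 (not isolated), via hemiketal alkoxide 5 (not isolated)
Conditions: 1 (excess), NaH, THF, 0 °C; then 2, KF, 18-crown-6, THF, 0 to 25 °C; AcOH quench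
Reagents that add atoms: none
Why: Proposed new method: fluoride unmasks benzyne 4 from 2, the pre-formed alkoxide 3 adds through oxygen (bond O1–C7a) and the ortho aryl anion so formed attacks the neighbouring lactone carbonyl (bond C3a–C3) to give the cis-fused hemiketal alkoxide 5, which opens to hydroxy ketone 6 on protonation; the closest known reaction types are the aryne annulation of salicylate esters to xanthones (O-arylation, then acyl capture of the aryl anion) and the Parham cyclization of ortho-metalated aryl ethers onto esters. Ring B closes by 5-exo-trig addition of the in-plane aryl carbanion to the lactone C=O. No stereocenter of the target is fixed here: the cis ring fusion of 5 is dictated by the bicyclo[3.3.0] geometry but vanishes on ring opening, and C2 of 6 is racemic and intentionally left epimerizable, α to the new ketone, for step 3. The step needs O-arylation by the alkoxide, acyl capture faster than protonation of the aryl anion, and no further arylation of the product: full deprotonation with NaH removes the O–H that would quench the carbanion, the 1,2-relationship of alkoxide and carbonyl in 1 makes acyl capture a five-membered closure, and an excess of 3 should outcompete the product for the aryne. The symmetric aryne raises no regiochemical question, and the lactone keeps the displaced alkoxide tethered as the hemiketal, so no free alkoxide leaving group is released.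

Step 2
Reactants: 6 racemic 2-(2-hydroxyethyl)-1-benzofuran-3(2H)-one
Product: 7 racemic 2-[2-(tert-butyldiphenylsilyloxy)ethyl]-1-benzofuran-3(2H)-one
Conditions: TBDPSCl, imidazole, DMF, 0 to 25 °C
Reagents that add atoms: tert-butyl(chloro)diphenylsilane, CC(C)(C)[Si](Cl)(c1ccccc1)c1ccccc1
Why: Silyl ether formation at the primary alcohol drains the ring–chain equilibrium of 6 through the open hydroxy ketone, so the hemiketal can no longer mask the ketone or dehydrate to a benzofuran in step 3.

Step 3
Reactants: 7 racemic 2-[2-(tert-butyldiphenylsilyloxy)ethyl]-1-benzofuran-3(2H)-one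
Product: 8 (2R,3R)-2-[2-(tert-butyldiphenylsilyloxy)ethyl]-2,3-dihydro-1-benzofuran-3-ol
Conditions: RuCl[(S,S)-TsDPEN](p-cymene) (cat.), HCO2H/Et3N (5:2), EtOAc, degassed, 30 °C
Reagents that add atoms: none
Why: Noyori–Ikariya asymmetric transfer hydrogenation under dynamic kinetic resolution: C2 (α to the ketone and to O1) should racemize through the enol faster than reduction, the (S,S)-catalyst is expected by the usual aryl ketone model to give the (3R)-carbinol, and hydride enters anti to the C2 chain, so C2 (R) and C3 (R) are set together as the cis pair.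

Step 4
Reactants: 8 (2R,3R)-2-[2-(tert-butyldiphenylsilyloxy)ethyl]-2,3-dihydro-1-benzofuran-3-ol
Product: 9 (2R,3R)-2-[2-(tert-butyldiphenylsilyloxy)ethyl]-2,3-dihydro-1-benzofuran-3-yl 3-methylbutanoate
Conditions: 3-methylbutanoic anhydride, Et3N, DMAP (cat.), CH2Cl2, 0 to 25 °C
Reagents that add atoms: 3-methylbutanoic anhydride, CC(C)CC(=O)OC(=O)CC(C)C
Why: DMAP-catalyzed acyl transfer esterifies the secondary benzylic alcohol with retention at C3 and installs the first isovalerate of the target.

Step 5
Reactants: 9 (2R,3R)-2-[2-(tert-butyldiphenylsilyloxy)ethyl]-2,3-dihydro-1-benzofuran-3-yl 3-methylbutanoate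
Product: 10 (2R,3R)-5-bromo-2-[2-(tert-butyldiphenylsilyloxy)ethyl]-2,3-dihydro-1-benzofuran-3-yl 3-methylbutanoate
Conditions: NBS, MeCN, 0 to 25 °C
Reagents that add atoms: N-bromosuccinimide, O=C1CCC(=O)N1Br
Why: Electrophilic aromatic bromination should go para to the ring oxygen O1, at C5, the most activated and least hindered position, under conditions that leave the silyl ether and the benzylic ester untouched.

Step 6
Reactants: 10 (2R,3R)-5-bromo-2-[2-(tert-butyldiphenylsilyloxy)ethyl]-2,3-dihydro-1-benzofuran-3-yl 3-methylbutanoate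
Product: 12 (2R,3R)-5-acetyl-2-[2-(tert-butyldiphenylsilyloxy)ethyl]-2,3-dihydro-1-benzofuran-3-yl 3-methylbutanoate, via enol ether 11 (not isolated)
Conditions: tributyl(1-ethoxyvinyl)stannane, PdCl2(PPh3)2 (cat.), toluene, 100 °C; then 1 M HCl, THF, 25 °C
Reagents that add atoms: tributyl(1-ethoxyvinyl)stannane, CCCC[Sn](CCCC)(CCCC)C(=C)OCC; water, O
Why: Stille coupling of the aryl bromide with the masked acetyl stannane, followed by mild acid hydrolysis of the enol ether, gives the methyl ketone under conditions the TBDPS ether and the C3 ester should tolerate.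

Step 7
Reactants: 12 (2R,3R)-5-acetyl-2-[2-(tert-butyldiphenylsilyloxy)ethyl]-2,3-dihydro-1-benzofuran-3-yl 3-methylbutanoate
Product: 13 (2R,3R)-2-[2-(tert-butyldiphenylsilyloxy)ethyl]-5-[(1R)-1-hydroxyethyl]-2,3-dihydro-1-benzofuran-3-yl 3-methylbutanoate
Conditions: RuCl[(R,R)-TsDPEN](p-cymene) (cat.), HCO2H/Et3N (5:2), 40 °C
Reagents that add atoms: none
Why: Noyori–Ikariya asymmetric transfer hydrogenation of the aryl methyl ketone; the (R,R)-catalyst should give the (R)-1-arylethanol by catalyst control, independent of the remote ring stereocenters, and formate does not reduce the ester.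

Step 8
Reactants: 13 (2R,3R)-2-[2-(tert-butyldiphenylsilyloxy)ethyl]-5-[(1R)-1-hydroxyethyl]-2,3-dihydro-1-benzofuran-3-yl 3-methylbutanoate
Product: 14 (2R,3R)-2-[2-(tert-butyldiphenylsilyloxy)ethyl]-5-[(1R)-1-(3-methylbutanoyloxy)ethyl]-2,3-dihydro-1-benzofuran-3-yl 3-methylbutanoate
Conditions: 3-methylbutanoic anhydride, Et3N, DMAP (cat.), CH2Cl2, 0 to 25 °C
Reagents that add atoms: 3-methylbutanoic anhydride, CC(C)CC(=O)OC(=O)CC(C)C
Why: DMAP-catalyzed acyl transfer esterifies the carbinol with retention under near-neutral conditions that avoid ionization of the para-alkoxybenzylic center.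

Step 9
Reactants: 14 (2R,3R)-2-[2-(tert-butyldiphenylsilyloxy)ethyl]-5-[(1R)-1-(3-methylbutanoyloxy)ethyl]-2,3-dihydro-1-benzofuran-3-yl 3-methylbutanoate
Product: 15 (2R,3R)-2-(2-hydroxyethyl)-5-[(1R)-1-(3-methylbutanoyloxy)ethyl]-2,3-dihydro-1-benzofuran-3-yl 3-methylbutanoate
Conditions: HF·pyridine, pyridine, THF, 0 to 25 °C
Reagents that add atoms: none
Why: Fluoride-mediated silyl ether cleavage; pyridine-buffered HF should leave both esters and the acid-sensitive benzylic C–O bonds intact and avoid base-induced acyl migration.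

Step 10
Reactants: 15 (2R,3R)-2-(2-hydroxyethyl)-5-[(1R)-1-(3-methylbutanoyloxy)ethyl]-2,3-dihydro-1-benzofuran-3-yl 3-methylbutanoate
Product: 16 (2R,3R)-5-[(1R)-1-(3-methylbutanoyloxy)ethyl]-2-(2-oxoethyl)-2,3-dihydro-1-benzofuran-3-yl 3-methylbutanoate
Conditions: Dess–Martin periodinane, pyridine, CH2Cl2, 0 to 25 °C
Reagents that add atoms: none
Why: Dess–Martin oxidation converts the primary alcohol to the aldehyde under buffered, non-basic conditions that should not trigger β-elimination of the aryloxy group.

Step 11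
Reactants: 16 (2R,3R)-5-[(1R)-1-(3-methylbutanoyloxy)ethyl]-2-(2-oxoethyl)-2,3-dihydro-1-benzofuran-3-yl 3-methylbutanoate
Product: 17 (2R,3R)-5-[(1R)-1-(3-methylbutanoyloxy)ethyl]-2-(3-oxoprop-1-en-2-yl)-2,3-dihydro-1-benzofuran-3-yl 3-methylbutanoate (target)
Conditions: (CH2=NMe2)I (Eschenmoser's salt), Et3N, CH2Cl2, 25 °C
Reagents that add atoms: N,N-dimethylmethyleneiminium iodide, C=[N+](C)C.[I-]
Why: Mannich α-methylenation of the aldehyde followed by elimination of dimethylamine installs the exocyclic methylene without touching a stereocenter, provided the reactive pre-formed iminium captures the aldehyde faster than it ring-opens.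

**Compound list**

1 | racemic α-hydroxy-γ-butyrolactone (3-hydroxyoxolan-2-one) | OC1CCOC1=O | starting material
2 | 2-(trimethylsilyl)phenyl trifluoromethanesulfonate | C[Si](C)(C)c1ccccc1OS(=O)(=O)C(F)(F)F | starting material
3 | sodium alkoxide of 1 (sodium 2-oxooxolan-3-olate), racemic | [Na+].[O-]C1CCOC1=O | intermediate
4 | benzyne (1,2-didehydrobenzene) | C1#CC=CC=C1 | intermediate
5 | sodium salt of the cis-fused bicyclic hemiketal alkoxide (furo[3,2-b]benzofuran skeleton; racemic, one enantiomer drawn) | [Na+].[O-][C@@]12OCC[C@@H]1Oc1ccccc12 | intermediate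
6 | racemic 2-(2-hydroxyethyl)-1-benzofuran-3(2H)-one (in equilibrium with its neutral cis-fused hemiketal) | OCCC1Oc2ccccc2C1=O | intermediate
7 | racemic 2-[2-(tert-butyldiphenylsilyloxy)ethyl]-1-benzofuran-3(2H)-one | CC(C)(C)[Si](OCCC1Oc2ccccc2C1=O)(c1ccccc1)c1ccccc1 | intermediate
8 | (2R,3R)-2-[2-(tert-butyldiphenylsilyloxy)ethyl]-2,3-dihydro-1-benzofuran-3-ol | CC(C)(C)[Si](OCC[C@H]1Oc2ccccc2[C@H]1O)(c1ccccc1)c1ccccc1 | intermediate
9 | (2R,3R)-2-[2-(tert-butyldiphenylsilyloxy)ethyl]-2,3-dihydro-1-benzofuran-3-yl 3-methylbutanoate | CC(C)(C)[Si](OCC[C@H]1Oc2ccccc2[C@H]1OC(=O)CC(C)C)(c1ccccc1)c1ccccc1 | intermediate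
10 | (2R,3R)-5-bromo-2-[2-(tert-butyldiphenylsilyloxy)ethyl]-2,3-dihydro-1-benzofuran-3-yl 3-methylbutanoate | CC(C)(C)[Si](OCC[C@H]1Oc2ccc(Br)cc2[C@H]1OC(=O)CC(C)C)(c1ccccc1)c1ccccc1 | intermediate
11 | (2R,3R)-2-[2-(tert-butyldiphenylsilyloxy)ethyl]-5-(1-ethoxyethenyl)-2,3-dihydro-1-benzofuran-3-yl 3-methylbutanoate | CC(C)(C)[Si](OCC[C@H]1Oc2ccc(C(=C)OCC)cc2[C@H]1OC(=O)CC(C)C)(c1ccccc1)c1ccccc1 | intermediate
12 | (2R,3R)-5-acetyl-2-[2-(tert-butyldiphenylsilyloxy)ethyl]-2,3-dihydro-1-benzofuran-3-yl 3-methylbutanoate | CC(C)(C)[Si](OCC[C@H]1Oc2ccc(C(C)=O)cc2[C@H]1OC(=O)CC(C)C)(c1ccccc1)c1ccccc1 | intermediate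
13 | (2R,3R)-2-[2-(tert-butyldiphenylsilyloxy)ethyl]-5-[(1R)-1-hydroxyethyl]-2,3-dihydro-1-benzofuran-3-yl 3-methylbutanoate | CC(C)(C)[Si](OCC[C@H]1Oc2ccc([C@@H](C)O)cc2[C@H]1OC(=O)CC(C)C)(c1ccccc1)c1ccccc1 | intermediate
14 | (2R,3R)-2-[2-(tert-butyldiphenylsilyloxy)ethyl]-5-[(1R)-1-(3-methylbutanoyloxy)ethyl]-2,3-dihydro-1-benzofuran-3-yl 3-methylbutanoate | CC(C)(C)[Si](OCC[C@H]1Oc2ccc([C@@H](C)OC(=O)CC(C)C)cc2[C@H]1OC(=O)CC(C)C)(c1ccccc1)c1ccccc1 | intermediate
15 | (2R,3R)-2-(2-hydroxyethyl)-5-[(1R)-1-(3-methylbutanoyloxy)ethyl]-2,3-dihydro-1-benzofuran-3-yl 3-methylbutanoate | OCC[C@H]1Oc2ccc([C@@H](C)OC(=O)CC(C)C)cc2[C@H]1OC(=O)CC(C)C | intermediate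
16 | (2R,3R)-5-[(1R)-1-(3-methylbutanoyloxy)ethyl]-2-(2-oxoethyl)-2,3-dihydro-1-benzofuran-3-yl 3-methylbutanoate | O=CC[C@H]1Oc2ccc([C@@H](C)OC(=O)CC(C)C)cc2[C@H]1OC(=O)CC(C)C | intermediate
17 | (2R,3R)-5-[(1R)-1-(3-methylbutanoyloxy)ethyl]-2-(3-oxoprop-1-en-2-yl)-2,3-dihydro-1-benzofuran-3-yl 3-methylbutanoate | C=C(C=O)[C@H]1Oc2ccc([C@@H](C)OC(=O)CC(C)C)cc2[C@H]1OC(=O)CC(C)C | target

**Step count and risks**

Total step count: 11. Longest linear sequence: 11 steps (1 and 2 to 17).

Steps most likely to fail:

Step 1 (proposed new method). The aryl anion may be protonated before it captures the lactone carbonyl, the product enolate or alkoxide may be arylated again by the aryne, or the alkoxide lactone may oligomerize by transesterification. Fallback with known chemistry, setting out from 1 and returning at 6: Mitsunobu etherification of 1 with 2-bromophenol (PPh3, DIAD, THF, 0 to 25 °C) should give racemic 3-(2-bromophenoxy)oxolan-2-one F1. Bromine–lithium exchange (n-BuLi, THF, −100 °C) and Parham cyclization of the aryllithium onto the lactone carbonyl, then an AcOH quench, should give 6.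

Step 11. The β-aryloxy aldehyde may undergo E1cB ring opening (retro-oxa-Michael) under the amine base and re-close with loss of the cis configuration at C2, or the Mannich base may eliminate incompletely. Fallback, setting out from 16 and returning at 17: enol silylation (TMSOTf, Et3N, CH2Cl2, −78 °C) should give the (2R,3R) trimethylsilyl enol ether F3 without a free enolate. A base-free Mukaiyama–Mannich reaction with (CH2=NMe2)I (CH2Cl2, 0 °C) should give the β-dimethylamino aldehyde F4 as a mixture of epimers at the new carbon. N-methylation (MeI, CH2Cl2) should give the trimethylammonium iodide F5, and Hofmann-type elimination with NaHCO3 should then give 17.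

Step 3. Facial discrimination on the α-aryloxy ketone may be insufficient, racemization at C2 may be slower than reduction, or the enol may be oxidized by air; any of these would lower enantiomeric or diastereomeric purity. Fallback, setting out from 7 and returning at 8: substrate-controlled reduction with LiBH(s-Bu)3 (THF, −78 °C; hydride anti to the C2 chain) should give the racemic cis alcohol F2. Resolution by preparative chromatography on a chiral stationary phase should then give 8.

**Further compounds**

F1 | step 1 | racemic 3-(2-bromophenoxy)oxolan-2-one | O=C1OCCC1Oc1ccccc1Br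
F2 | step 3 | racemic cis-2-[2-(tert-butyldiphenylsilyloxy)ethyl]-2,3-dihydro-1-benzofuran-3-ol (1:1 mixture of the (2R,3R) and (2S,3S) forms) | CC(C)(C)[Si](OCC[C@H]1Oc2ccccc2[C@H]1O)(c1ccccc1)c1ccccc1.CC(C)(C)[Si](OCC[C@@H]1Oc2ccccc2[C@@H]1O)(c1ccccc1)c1ccccc1
F3 | step 11 | (2R,3R)-5-[(1R)-1-(3-methylbutanoyloxy)ethyl]-2-[2-(trimethylsilyloxy)ethenyl]-2,3-dihydro-1-benzofuran-3-yl 3-methylbutanoate (E/Z mixture) | C[Si](C)(C)OC=C[C@H]1Oc2ccc([C@@H](C)OC(=O)CC(C)C)cc2[C@H]1OC(=O)CC(C)C
F4 | step 11 | (2R,3R)-2-[1-(dimethylamino)-3-oxopropan-2-yl]-5-[(1R)-1-(3-methylbutanoyloxy)ethyl]-2,3-dihydro-1-benzofuran-3-yl 3-methylbutanoate (epimers at the side-chain carbon) | CN(C)CC(C=O)[C@H]1Oc2ccc([C@@H](C)OC(=O)CC(C)C)cc2[C@H]1OC(=O)CC(C)C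
F5 | step 11 | trimethylammonium iodide obtained by N-methylation of F4 | C[N+](C)(C)CC(C=O)[C@H]1Oc2ccc([C@@H](C)OC(=O)CC(C)C)cc2[C@H]1OC(=O)CC(C)C.[I-]
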